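**Assumption:** the SMILES is read as (3S,4R,5S,9R,10S,13R), an ent-labdane. Labdane locants C1–C20 are used for all intermediates (ring A = C1–C5 + C10, ring B = C5–C10, acetoxymethyl carbon = C19), and "syn/anti" refers to the face of the C10 methyl. Both C6 epimers of compound 8 converge in step 5.

## Retrosynthetic overview

1. Target ⇐ C15 primary alcohol (oxidation) ⇐ ring A formed from a five-membered ring C1–C2–C3–C5–C10 by a 1,2-shift of C5 from C3 to C4.
2. Enabling feature: on ring A the C3 carbinol, the quaternary C4 (CH3, CH2OAc) and O-19 form a 1,3-diol monoacetate next to ring-fusion carbon C5. This is the retron of a semipinacol ring expansion of a tertiary C3 cyclopentanol bearing a 2-methyloxirane (C4, C18, C19), coupled to an Evans–Tishchenko reduction by acetaldehyde that puts the acetate on O-19 and leaves the axial 3-OH free.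
3. The hydrindanone precursor ⇐ (S)-carvone, which is ring B with C5 bought and C7=C8/C17 in place. C10 comes from two alkylations, the C9 side chain from an (R)-citronellol-derived five-carbon alkyllithium followed by palladium/formate hydrogenolysis, C3/C2 from the isopropenyl group, and C1 from an orthoformate.
4. Ring order: ring B (bought) → five-membered ring by aldol condensation (step 9) → ring A by ring expansion (step 13).
5. Stereo relay: C5 → C10 → C9 → C3 → C4 (directed epoxidation) → C4 and C3 fixed mechanistically in the key step; C13 is bought.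

Key step: step 13

## Route

Step 1
Reactants: 1 (R)-(+)-citronellol
Product: 2 (R)-citronellyl triisopropylsilyl ether
Conditions: iPr3SiCl, imidazole, DMF, rt
Reagents that add atoms: triisopropylsilyl chloride, CC(C)[Si](Cl)(C(C)C)C(C)C
Why: Standard imidazole-promoted silylation of the primary alcohol; the stereocentre (future C13) is untouched.

Step 2
Reactants: 2 (R)-citronellyl triisopropylsilyl ether
Product: 4 (4R)-4-methyl-6-(triisopropylsilyloxy)hexanoic acid, via aldehyde 3 (not isolated)
Conditions: RuCl3 (2 mol%), NaIO4, CCl4/MeCN/H2O, rt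
Reagents that add atoms: sodium periodate, [Na+].[O-]I(=O)(=O)=O; water, O
Why: RuO4/periodate oxidative cleavage of the trisubstituted alkene should give the acid with loss of acetone; the silyl ether and the remote stereocentre are inert.

Step 3
Reactants: 4 (4R)-4-methyl-6-(triisopropylsilyloxy)hexanoic acid
Product: 6 (3S)-5-iodo-3-methylpentyl triisopropylsilyl ether, via acyl hypoiodite 5 (not isolated)
Conditions: PhI(OAc)2, I2, CCl4, hν, reflux
Reagents that add atoms: iodine, II
Why: Hunsdiecker-type radical iododecarboxylation through the acyl hypoiodite should shorten the chain by one carbon to the primary iodide without touching the stereocentre (the descriptor changes only because of CIP priorities).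

Step 4
Reactants: 7 (S)-(+)-carvone
Product: 8 (5S,6R)-6-methylcarvone (trans; cis epimer converges)
Conditions: LiN(iPr)2, THF, −78 °C; CH3I, −78 to 0 °C
Reagents that add atoms: iodomethane, CI
Why: Kinetic α′-enolate alkylation of carvone; the new C6 centre (expected mainly trans) is erased in step 5, so its configuration does not matter.

Step 5
Reactants: 8 (5S,6R)-6-methylcarvone
Product: 10 (5R,6S)-6-(dimethoxymethyl)-6-methylcarvone (CH(OMe)2 trans and CH3 cis to the isopropenyl group), via silyl dienol ether 9 (not isolated)
Conditions: LiN(iPr)2, THF, −78 °C; Me3SiCl; then HC(OMe)3, Me3SiOTf (cat.), CH2Cl2, −78 °C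
Reagents that add atoms: trimethyl orthoformate, COC(OC)OC
Why: Mukaiyama-type alkylation of the tetrasubstituted silyl enol ether by the dimethoxycarbenium ion should create quaternary C10; the electrophile enters anti to the C5 isopropenyl group, which places the methyl syn to it (the future trans ring fusion) and installs C1 as a masked, non-enolisable aldehyde.

Step 6
Reactants: 6 (3S)-5-iodo-3-methylpentyl triisopropylsilyl ether; 10 (5R,6S)-6-(dimethoxymethyl)-6-methylcarvone
Product: 13 tertiary allylic methyl carbonate (carbonate syn and side chain anti to the C10 methyl), via alkyllithium 11 (not isolated), via lithium alkoxide 12 (not isolated)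
Conditions: 6, tBuLi (2.1 equiv), Et2O, −78 °C; then 10, −78 to −20 °C; then ClCO2CH3, −78 to 0 °C
Reagents that add atoms: methyl chloroformate, COC(=O)Cl
Why: Iodine–lithium exchange followed by 1,2-addition of the primary alkyllithium to the non-enolisable enone carbonyl, anti to the axial C10 methyl, should set the C9 carbinol with O syn to that methyl; the hindered alkoxide is acylated in situ to give the leaving group for step 7.

Step 7
Reactants: 13 tertiary allylic methyl carbonate
Product: 14 ring B unit with C7=C8, 9-H anti and side chain syn to the C10 methyl, 10-CH(OMe)2 and 5-isopropenyl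
Conditions: Pd(OAc)2 (5 mol%), PBu3 (5 mol%), HCO2H, Et3N, THF, 40 °C
Reagents that add atoms: none
Why: Palladium-catalysed formate hydrogenolysis of an allylic carbonate (Tsuji–Trost-type ionisation, then hydride transfer from the palladium formate): zerovalent palladium ionises anti to the carbonate and hydride is delivered from the metal face to the more substituted allyl terminus C9, so C9–H should form anti to the C10 methyl with net inversion while the double bond stays at C7=C8.

Step 8
Reactants: 14 ring B unit with C7=C8
Product: 16 methyl ketone (5-acetyl, 10-CH(OMe)2), via diol 15 (not isolated)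
Conditions: K2OsO4·2H2O (1 mol%), (DHQD)2PHAL (2 mol%), N-methylmorpholine N-oxide, tBuOH/H2O, 0 °C; then NaIO4, THF/H2O, rt
Reagents that add atoms: N-methylmorpholine N-oxide, C[N+]1([O-])CCOCC1 (oxygen relayed by the osmium catalyst)
Why: Ligand-accelerated osmium-catalysed dihydroxylation should select the exocyclic 1,1-disubstituted alkene over the hindered endocyclic trisubstituted one (cyclic trisubstituted alkenes fit the ligand pocket poorly); periodate glycol cleavage (Lemieux–Johnson-type sequence) then gives the methyl ketone that supplies C3 and C2.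

Step 9
Reactants: 16 methyl ketone
Product: 18 trans-fused cyclopentenone (1-en-3-one; 5-H anti to the C10 methyl), via keto aldehyde 17 (not isolated)
Conditions: 1 M HCl, THF, rt; then Bn2NH·CF3CO2H, benzene, 50 °C
Reagents that add atoms: none
Why: Acetal hydrolysis unmasks the C1 aldehyde, and an amine-salt-catalysed intramolecular aldol condensation (5-(enolexo)-exo-trig) of the methyl ketone closes the five-membered ring between the trans-diequatorial C5 and C10 substituents; the mild catalyst is chosen so that H-5 is not epimerised.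

Step 10
Reactants: 18 trans-fused cyclopentenone
Product: 20 trans-hydrindanone (3-ketone; 5-H anti to the C10 methyl), via silyl enol ether 19 (not isolated)
Conditions: RhCl(PPh3)3 (1 mol%), Et3SiH, benzene, 60 °C; then 0.5 M HCl, THF, 0 °C
Reagents that add atoms: none
Why: Rhodium-catalysed 1,4-hydrosilylation of the enone leaves the trisubstituted alkene alone, and mild acidic hydrolysis of the silyl enol ether gives the saturated ketone without base, so the trans ring fusion at C5 should be kept.

Step 11
Reactants: 20 trans-hydrindanone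
Product: 21 tertiary allylic alcohol (3-OH syn to the C10 methyl; isopropenyl syn to H-5)
Conditions: CeCl3, CH2=C(CH3)MgBr, THF, −78 °C
Reagents that add atoms: isopropenylmagnesium bromide, C=C(C)[Mg]Br
Why: Organocerium 1,2-addition is non-basic (no enolisation of the epimerisable ketone) and should occur from the face anti to the angular C10 methyl, setting C3 as (R) with OH syn to that methyl.

Step 12
Reactants: 21 tertiary allylic alcohol
Product: 22 α-hydroxy epoxide (C3 carbinol bearing an (S)-2-methyloxiran-2-yl group)
Conditions: VO(acac)2 (3 mol%), tBuOOH, CH2Cl2, 0 °C to rt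
Reagents that add atoms: tert-butyl hydroperoxide, CC(C)(C)OO
Why: Vanadium-catalysed hydroxyl-directed epoxidation should take the allylic 1,1-disubstituted alkene far faster than the remote ring alkene; in the favoured transition state (O–C3–C4=C19 dihedral about 45°) the ring CH2 (C2) eclipses the C4 methyl to minimise A(1,2) strain and ring-fusion carbon C5 lies anti to the incoming oxygen, which should fix C4 as (S).

Step 13
Reactants: 22 α-hydroxy epoxide
Product: 25 (3S,4R,5S,9R,10S,13R)-19-acetoxy-15-(triisopropylsilyloxy)labd-7-en-3-ol, via hydroxy ketone 23 (not isolated), via hemiacetal 24 (not isolated)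
Conditions: SmI2 (0.3 equiv), CH3CHO (8 equiv), THF, −10 °C to rt
Reagents that add atoms: acetaldehyde, CC=O
Why: Trivalent samarium (formed from SmI2 and the aldehyde) chelates the tertiary alkoxide and the epoxide oxygen, the tertiary C4–O bond ionises and ring-fusion carbon C5 shifts from C3 to C4 anti to the departing oxygen (semipinacol 1,2-shift) to give cyclohexanone 23; its C19 samarium alkoxide adds acetaldehyde and hemiacetal 24 transfers hydride to the C3 ketone through a six-membered chair (Evans–Tishchenko), leaving the acetate on O-19. The closest known reaction type is the samarium-catalysed tandem semipinacol rearrangement/Tishchenko reduction of tertiary α-hydroxy epoxides with aldehydes to 2-quaternary 1,3-diol monoesters. Ring A is not closed by a cyclisation: it arises by ring expansion (five to six) through the 1,2-carbon shift, with retention at the migrating C5, so the trans ring fusion is carried over. C4 is set by invertive substitution at the epoxide carbon (configuration relayed from step 12), and C3 by intramolecular hydride delivery from the C19 side, which gives the axial alcohol trans to CH2OAc. The step needs C5 rather than C2 to migrate; this is secured by the chelate rotamer that places C5 antiperiplanar to C4–O, by the higher migratory aptitude of the more substituted carbon and by relief of trans-hydrindane strain. The position of the acetate is fixed by the mechanism, since the ester forms on the oxygen that carried the hemiacetal.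

Step 14
Reactants: 25 19-acetoxy-15-(triisopropylsilyloxy)labd-7-en-3-ol
Product: 26 (3S,4R,5S,9R,10S,13R)-19-acetoxylabd-7-ene-3,15-diol
Conditions: HF·pyridine, pyridine, THF, 0 °C to rt
Reagents that add atoms: none
Why: Fluoride-mediated cleavage of the primary silyl ether under buffered conditions should leave the acetate (no acyl migration), the axial alcohol and the alkene untouched.

Step 15
Reactants: 26 19-acetoxylabd-7-ene-3,15-diol
Product: 28 CNP0218903.1, (3S,4R,5S,9R,10S,13R)-19-acetoxy-3-hydroxylabd-7-en-15-oic acid, via aldehyde 27 (not isolated)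
Conditions: TEMPO (0.2 equiv), PhI(OAc)2 (2.5 equiv), MeCN/H2O, rt
Reagents that add atoms: water, O
Why: Oxoammonium (TEMPO)-catalysed oxidation with PhI(OAc)2 in aqueous acetonitrile should take the primary alcohol through the aldehyde hydrate to the acid while discriminating against the hindered axial neopentylic C3 alcohol.

## Compound list

1 | (R)-(+)-citronellol | OCC[C@H](C)CCC=C(C)C | starting material
2 | (R)-citronellyl triisopropylsilyl ether | CC(C)[Si](OCC[C@H](C)CCC=C(C)C)(C(C)C)C(C)C | intermediate
3 | (4R)-4-methyl-6-(triisopropylsilyloxy)hexanal (not isolated) | O=CCC[C@@H](C)CCO[Si](C(C)C)(C(C)C)C(C)C | intermediate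
4 | (4R)-4-methyl-6-(triisopropylsilyloxy)hexanoic acid | OC(=O)CC[C@@H](C)CCO[Si](C(C)C)(C(C)C)C(C)C | intermediate
5 | acyl hypoiodite of acid 4 (not isolated) | IOC(=O)CC[C@@H](C)CCO[Si](C(C)C)(C(C)C)C(C)C | intermediate
6 | (3S)-5-iodo-3-methylpentyl triisopropylsilyl ether | ICC[C@@H](C)CCO[Si](C(C)C)(C(C)C)C(C)C | intermediate
7 | (S)-(+)-carvone | C=C(C)[C@H]1CC=C(C)C(=O)C1 | starting material
8 | (5S,6R)-6-methylcarvone (trans; cis epimer converges) | C=C(C)[C@H]1CC=C(C)C(=O)[C@@H]1C | intermediate
9 | trimethylsilyl dienol ether of 8 (not isolated) | C=C(C)[C@H]1CC=C(C)C(O[Si](C)(C)C)=C1C | intermediate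
10 | (5R,6S)-6-(dimethoxymethyl)-6-methylcarvone | C=C(C)[C@H]1CC=C(C)C(=O)[C@]1(C)C(OC)OC | intermediate
11 | (3R)-3-methyl-5-(triisopropylsilyloxy)pentyllithium (not isolated) | [Li]CC[C@@H](C)CCO[Si](C(C)C)(C(C)C)C(C)C | intermediate
12 | lithium alkoxide from addition of 11 to 10 (not isolated) | C=C(C)[C@H]1CC=C(C)[C@@](CC[C@@H](C)CCO[Si](C(C)C)(C(C)C)C(C)C)(O[Li])[C@]1(C)C(OC)OC | intermediate
13 | tertiary allylic methyl carbonate (carbonate syn to the C10 methyl) | C=C(C)[C@H]1CC=C(C)[C@@](CC[C@@H](C)CCO[Si](C(C)C)(C(C)C)C(C)C)(OC(=O)OC)[C@]1(C)C(OC)OC | intermediate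
14 | ring B unit with C7=C8 (9-H anti to the C10 methyl) | C=C(C)[C@H]1CC=C(C)[C@@H](CC[C@@H](C)CCO[Si](C(C)C)(C(C)C)C(C)C)[C@]1(C)C(OC)OC | intermediate
15 | vicinal diol from the isopropenyl group of 14 (carbinol epimers; not isolated) | CC(O)(CO)[C@H]1CC=C(C)[C@@H](CC[C@@H](C)CCO[Si](C(C)C)(C(C)C)C(C)C)[C@]1(C)C(OC)OC | intermediate
16 | methyl ketone (5-acetyl, 10-dimethoxymethyl) | CC(=O)[C@H]1CC=C(C)[C@@H](CC[C@@H](C)CCO[Si](C(C)C)(C(C)C)C(C)C)[C@]1(C)C(OC)OC | intermediate
17 | keto aldehyde (5-acetyl, 10-formyl; not isolated) | CC(=O)[C@H]1CC=C(C)[C@@H](CC[C@@H](C)CCO[Si](C(C)C)(C(C)C)C(C)C)[C@]1(C)C=O | intermediate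
18 | trans-fused cyclopentenone (1-en-3-one) | O=C1[C@H]2CC=C(C)[C@@H](CC[C@@H](C)CCO[Si](C(C)C)(C(C)C)C(C)C)[C@]2(C)C=C1 | intermediate
19 | triethylsilyl enol ether (C2=C3; not isolated) | CC[Si](CC)(CC)OC1=CC[C@@]2(C)[C@H](CC[C@@H](C)CCO[Si](C(C)C)(C(C)C)C(C)C)C(C)=CC[C@H]12 | intermediate
20 | trans-hydrindanone (3-ketone) | O=C1[C@H]2CC=C(C)[C@@H](CC[C@@H](C)CCO[Si](C(C)C)(C(C)C)C(C)C)[C@]2(C)CC1 | intermediate
21 | tertiary allylic alcohol (3-OH syn to the C10 methyl) | C=C(C)[C@]1(O)[C@H]2CC=C(C)[C@@H](CC[C@@H](C)CCO[Si](C(C)C)(C(C)C)C(C)C)[C@]2(C)CC1 | intermediate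
22 | α-hydroxy epoxide (C3 carbinol with (S)-2-methyloxiran-2-yl) | C[C@]3(CO3)[C@]1(O)[C@H]2CC=C(C)[C@@H](CC[C@@H](C)CCO[Si](C(C)C)(C(C)C)C(C)C)[C@]2(C)CC1 | intermediate
23 | β-hydroxy ketone (ring A formed; 3-oxo, 19-OH; not isolated) | OC[C@@]1(C)[C@H]2CC=C(C)[C@@H](CC[C@@H](C)CCO[Si](C(C)C)(C(C)C)C(C)C)[C@]2(C)CCC1=O | intermediate
24 | acetaldehyde hemiacetal of 23 (samarium alkoxide in the flask; not isolated) | CC(O)OC[C@@]1(C)[C@H]2CC=C(C)[C@@H](CC[C@@H](C)CCO[Si](C(C)C)(C(C)C)C(C)C)[C@]2(C)CCC1=O | intermediate
25 | (3S,4R,5S,9R,10S,13R)-19-acetoxy-15-(triisopropylsilyloxy)labd-7-en-3-ol | CC(=O)OC[C@@]1(C)[C@H]2CC=C(C)[C@@H](CC[C@@H](C)CCO[Si](C(C)C)(C(C)C)C(C)C)[C@]2(C)CC[C@@H]1O | intermediate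
26 | (3S,4R,5S,9R,10S,13R)-19-acetoxylabd-7-ene-3,15-diol | CC(=O)OC[C@@]1(C)[C@H]2CC=C(C)[C@@H](CC[C@@H](C)CCO)[C@]2(C)CC[C@@H]1O | intermediate
27 | (3S,4R,5S,9R,10S,13R)-19-acetoxy-3-hydroxylabd-7-en-15-al (not isolated) | CC(=O)OC[C@@]1(C)[C@H]2CC=C(C)[C@@H](CC[C@@H](C)CC=O)[C@]2(C)CC[C@@H]1O | intermediate
28 | CNP0218903.1, (3S,4R,5S,9R,10S,13R)-19-acetoxy-3-hydroxylabd-7-en-15-oic acid | CC(=O)OC[C@@]1(C)[C@H]2CC=C(C)[C@@H](CC[C@@H](C)CC(=O)O)[C@]2(C)CC[C@@H]1O | target

## Step count and risks

Total step count: 15. Longest linear sequence: 13 steps (steps 1–3 and 6–15; 12 steps from carvone).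

**Step 7.** The hydride may be delivered to the wrong allyl terminus (giving the tetrasubstituted C8=C9 alkene), the π-allyl intermediate may lose a β-hydrogen to give dienes, or the hindered tertiary carbonate may ionise sluggishly. The fallback sets out from ketone 10 and returns at 14. Alkyllithium 11 is added to 10 as in step 6, but the alkoxide is quenched with NH4Cl to give tertiary allylic alcohol F1. C5H5NH[CrO3Cl] with NaOAc in CH2Cl2 effects oxidative 1,3-transposition (Babler–Dauben) to the transposed enone F2, which now carries the side chain on the β-carbon C9. Li/NH3 in THF at −78 °C, followed by PhNTf2, gives enol triflate F3; axial protonation at C9 anti to the axial C10 methyl should leave the side chain equatorial and fix the enol double bond at C7=C8. Pd(OAc)2/PPh3 with HCO2H and Bu3N in DMF at 60 °C then reduces the triflate to 14.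

**Step 12.** Facial selectivity of the hydroxyl-directed oxygen transfer may be poor (including relay of any wrong C3 epimer from step 11 into C4), or oxygen may be delivered to the bishomoallylic ring alkene. The fallback sets out from ketone 20 and returns at 22, and uses no electrophilic oxidant. CH2=C(OEt)Li in THF at −78 °C adds anti to the angular methyl to give enol ether adduct F4, and 0.1 M HCl in THF hydrolyses it to α-hydroxy methyl ketone F5. Corey–Chaykovsky methylene transfer with dimethylsulfonium methylide (Me3S+ I−, NaH, DMSO/THF) then forms the oxirane 22. Under polar Felkin–Anh control (C3–O anti to the incoming ylide, approach past the ring CH2 rather than the ring-fusion CH) the same C4 configuration is expected, from a control element independent of hydroxyl direction.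

**Step 13.** The Lewis acid may induce migration of the wrong ring bond (C2), isomerise the epoxide to an allylic alcohol, or allow retro-aldol loss of formaldehyde from the β-hydroxy ketone before hydride transfer. The fallback sets out from 22 and returns at 25, and separates the three events. ZnBr2 (or BF3·OEt2) in CH2Cl2 at −78 °C gives the isolated β-hydroxy ketone 23. Me4NBH(OAc)3 in MeCN/AcOH at −30 °C (Saksena–Evans hydroxyl-directed reduction, hydride delivered from the C19 side) gives diol F6 with the axial 3-OH. AcCl and 2,4,6-collidine in CH2Cl2 at −78 °C then acetylate only the primary hydroxyl to give 25.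

Further compounds
F1 | step 7 | tertiary allylic alcohol (9-OH syn to the C10 methyl) | C=C(C)[C@H]1CC=C(C)[C@@](CC[C@@H](C)CCO[Si](C(C)C)(C(C)C)C(C)C)(O)[C@]1(C)C(OC)OC
F2 | step 7 | transposed enone (7-oxo, C8=C9, side chain on C9) | C=C(C)[C@H]1CC(=O)C(C)=C(CC[C@@H](C)CCO[Si](C(C)C)(C(C)C)C(C)C)[C@]1(C)C(OC)OC
F3 | step 7 | enol triflate (C7 triflate, C7=C8, 9-H anti to the C10 methyl) | C=C(C)[C@H]1CC(OS(=O)(=O)C(F)(F)F)=C(C)[C@@H](CC[C@@H](C)CCO[Si](C(C)C)(C(C)C)C(C)C)[C@]1(C)C(OC)OC
F4 | step 12 | enol ether adduct (C3 carbinol with 1-ethoxyvinyl) | C=C(OCC)[C@]1(O)[C@H]2CC=C(C)[C@@H](CC[C@@H](C)CCO[Si](C(C)C)(C(C)C)C(C)C)[C@]2(C)CC1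
F5 | step 12 | α-hydroxy methyl ketone (C3 carbinol with acetyl) | CC(=O)[C@]1(O)[C@H]2CC=C(C)[C@@H](CC[C@@H](C)CCO[Si](C(C)C)(C(C)C)C(C)C)[C@]2(C)CC1
F6 | step 13 | (3S,4R,5S,9R,10S,13R)-15-(triisopropylsilyloxy)labd-7-ene-3,19-diol | OC[C@@]1(C)[C@H]2CC=C(C)[C@@H](CC[C@@H](C)CCO[Si](C(C)C)(C(C)C)C(C)C)[C@]2(C)CC[C@@H]1O
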